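**Numbering.** Compounds 1–14 are fixed by the steps below. A-labels belong to the alternatives and F-labels to the fallbacks.

## The problem

1. In target 14 one carbon is both C1 of a 7-methoxy-2-(2-hydroxyethyl)isoindolin-3-one (N2, C3=O, C3a–C7a) and C2' of a 2H-naphtho[1,8-bc]furan (O1', C2a', C3'–OH, C4', C5', C5a', C6', C7'–CH3, C8', C8a', C8b'). These locants are used for the same atoms in every precursor.
2. This carbon carries N2, O1', C7a and C2a' and is the only stereocentre (S). No neighbour can control it, so its configuration must come from a catalyst or reagent acting on a flat precursor.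
3. It is very crowded, flanked by C7–OCH3, C3'–OH, the peri oxygen O1' and the N-substituent. At the ketone level it corresponds to a diaryl ketone with four ortho substituents, a poor object for carbonyl addition.
4. It is an N-acyl N,O-ketal with an aryloxide leaving group and an ortho-hydroxyl donor. It can therefore ionise at C1–O1' under acid or base (N-acyliminium ion or ortho-quinone methide), which racemises it, so it should be made late and mildly and then left alone.
5. The naphthalene has a 1,2,6,8 pattern (C2a', C3'–O, C7'–CH3, C8a'–O) that no cheap naphthalene carries. The methyl group is meta to both oxygens and cannot be placed by electrophilic substitution.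
6. A free naphthol, a primary alcohol and a lactam must come through the route.
7. The feature that opens the problem is the position of the C3' hydroxyl. The chain O–C3'=C2a'–C1–N2 is the enol of a β-amido ketone, so cleavage of N2–C1 (retro-aza-Michael) turns ring C2a'–C3'–C4'–C5'–C5a'–C8b' into a cross-conjugated dienone and ring O1'–C1–C2a'–C8b'–C8a' into an aromatic furan.
8. The result, 12, is a flat, achiral 3-acyl-2-arylbenzofuran and an isomer of 14.

## Retrosynthesis

**14 to 12 (cut N2–C1).**
- Of the four bonds at C1, this is the only one whose cleavage leaves a stable, neutral molecule: N2 becomes an amide N–H, C3'–OH becomes C3'=O, and C2a'=C1 completes a furan.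
- Cutting C1–O1' instead gives the ring-opened ortho-quinone methide (A7 below). Its peri hydroxyl sits about 2.5 Å from the acceptor carbon, so the closure needs no catalyst and none can steer it. It is also the channel by which 14 racemises.
- Cutting C1–C2a' or C1–C7a leads back to the tetra-ortho diaryl ketone (A3 below).
- Precursor 12 has no stereocentre and no sp3 carbon in its core.
- The forward reaction adds a weakly nucleophilic secondary amide to a weakly electrophilic vinylogous ester, which leaves room for a chiral Brønsted acid. It must pick one face of the tricycle (through cation 13) and must not be reversible.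

**12 to 11 to 10 (cut C5'–C5a', then C3'–C2a' and C3'–C4').**
- The dienone ring is opened by a retro-Heck cut to vinyl ketone 11, and then by a retro-carbonylative Stille cut to iodide/triflate 10. The three-carbon bridge is carbon monoxide plus a vinyl group.
- An acid-mediated acylation of C2a' would be the neighbouring way to close this ring, but any strong acid would also close 12 without control. The palladium sequence is neutral or mildly basic.
- The tricycle is reduced to a benzofuran with two leaving groups.
- The forward steps need iodide to react before triflate (the intrinsic order) and a 6-endo insertion.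

**10 to 9 to 8 to 7 (functional groups only).**
- Iodine goes to C2a', the innately nucleophilic C3 of a 2-arylbenzofuran.
- The triflate comes from the phenol on C5a', and the amide from a methyl ester.
- The amide is installed only after the alkyne is consumed, so that an o-alkynylbenzamide, which would close through nitrogen, never exists.

**7 to 2 + 5 (cut O1'–C1 and C2a'–C8b').**
- The benzofuran is opened to alkynylresorcinol 6, and then to iodide 2 and alkyne 5.
- The two alkyne carbons become C1 and C2a'. The most hindered C–C bond of the target is thus introduced as a triple bond, and the bonds from C1 to C7a and to O1' are made while C1 is sp-hybridised and sterically undemanding.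
- Iodide 2 is mirror-symmetric, so either hydroxyl may close the furan. The other hydroxyl is left exactly on C5a', where carbon must later be attached.

**5 to 4 to 3, and 2 to 1.**
- Alkyne 5 comes from bromide 3 by Sonogashira coupling and desilylation.
- Iodide 2 comes from orcinol 1, which already holds the methyl group meta to both oxygens.
- Two benzene building blocks therefore replace a tetrasubstituted naphthalene.

## Roads not taken

**Alternative 1: cut C1–C2a' at the ketone level (the obvious route).**
- *Forward:* bromide A1 is metalated and added to anhydride A2 to give keto acid A3. Condensation with the amino alcohol and acid then removes the acetals and closes both rings.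
- *Weaknesses:*
  - A1 needs the 1,2,6,8-substituted naphthalene, and so several steps of arene construction.
  - A nucleophile flanked by an ortho and a peri alkoxy group must attack the more hindered carbonyl of A2, next to OCH3, so both rate and regiochemistry are doubtful.
  - The final closure runs through the N-acyliminium ion with the peri hydroxyl and offers no handle for stereocontrol, so a resolution must follow.
- *Why the chosen plan is better:* it makes the same bonds at sp and sp2 carbon and keeps the stereocentre for a catalysed step.

**Alternative 2: cut C1–C2a' at the aldehyde level and C1–O1' oxidatively.**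
- *Forward:* diol A4 and hydroxylactam A5 combine in an aza-Friedel–Crafts (Betti-type) reaction to give A6. Dehydrogenation gives ortho-quinone methide A7, which closes through the peri hydroxyl.
- *Merits:* it is short and avoids the ketone.
- *Weaknesses:*
  - A4 has three nucleophilic carbons. The wanted one, C8, is the most crowded, while C2 and C4 are activated by the 1-hydroxyl, and nothing in the structure secures C8.
  - A4 must itself be made, because of its methyl group.
  - The oxidant meets an electron-rich naphthalenediol.
  - A7 closes faster than a catalyst can bind.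

**Alternative 3: cut C1–C7a, a [4+1] union.**
- *Forward:* amide A8 is lithiated at the carbon between OCH3 and the carboxamide and added to peri-lactone A9. The tertiary hydroxylactam A10 is then closed with a chiral acid.
- *Merit:* the C–C bond formation is attractive.
- *Weaknesses:*
  - A9 again presupposes the substituted naphthalene plus a C1 unit at the peri position.
  - Two protecting groups must be removed after the labile centre is set.
  - The stereo-determining closure passes through the same N-acyliminium ion that the product regenerates with the same acid. Forward and reverse barriers are therefore similar, and selectivity can drain away.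
- *Why the chosen plan is better:* in the chosen plan the reverse reaction has to destroy a naphthalene ring.

Key step: step 10

Assumption: the descriptor of C1 in the given SMILES is S (O1' > N2 > C7a > C2a'; C7a outranks C2a' because its ortho oxygen carries CH3 and not H).

Assumption: no precedent fixes the sense of induction in step 10. A first run shows which enantiomer of the acid favours the (S)-product, and that one is to be used.

Assumption: 3 is taken as a catalogue compound; starting from the corresponding acid would add one esterification.

## Steps

Step 1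
Reactants: 1 orcinol (5-methylbenzene-1,3-diol)
Product: 2 2-iodo-5-methylbenzene-1,3-diol
Conditions: I2 (1.05 equiv), NaHCO3 (1.1 equiv), H2O–THF, 0 °C to rt
Reagents that add atoms: iodine, II
Why: Electrophilic iodination of a resorcinol in aqueous hydrogen carbonate goes to the carbon between the two hydroxyls (the 2-iodoresorcinol procedure); the product keeps the mirror plane that makes step 4 free of regiochemical choice.

Step 2
Reactants: 3 methyl 2-bromo-3-methoxybenzoate
Product: 4 methyl 3-methoxy-2-[(trimethylsilyl)ethynyl]benzoate
Conditions: ethynyltrimethylsilane (1.5 equiv), PdCl2(PPh3)2 (3 mol %), CuI (5 mol %), Et3N, sealed tube, 80 °C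
Reagents that add atoms: ethynyltrimethylsilane, C#C[Si](C)(C)C
Why: Sonogashira coupling; the ortho ester activates the C–Br bond and the linear alkyne tolerates two ortho substituents.

Step 3
Reactants: 4 methyl 3-methoxy-2-[(trimethylsilyl)ethynyl]benzoate
Product: 5 methyl 2-ethynyl-3-methoxybenzoate
Conditions: K2CO3 (0.2 equiv), MeOH, rt
Reagents that add atoms: none
Why: Base-catalysed protodesilylation of an alkynylsilane; ester exchange with methanol is degenerate for the methyl ester.

Step 4
Reactants: 2 2-iodo-5-methylbenzene-1,3-diol; 5 methyl 2-ethynyl-3-methoxybenzoate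
Product: 7 methyl 2-(4-hydroxy-6-methyl-1-benzofuran-2-yl)-3-methoxybenzoate, via alkynylresorcinol 6 (not isolated)
Conditions: PdCl2(PPh3)2 (3 mol %), CuI (5 mol %), Et3N, DMF, argon, rt then 70 °C
Reagents that add atoms: none
Why: Sonogashira coupling followed by metal-promoted 5-endo-dig hydroalkoxylation of the o-alkynylphenol (Castro–Stephens-type benzofuran synthesis). The two hydroxyls of 6 are equivalent, so one benzofuran results and the spare hydroxyl sits on C5a'. The ester has no N–H that could compete for the alkyne.

Step 5
Reactants: 7 methyl 2-(4-hydroxy-6-methyl-1-benzofuran-2-yl)-3-methoxybenzoate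
Product: 8 N-(2-hydroxyethyl)-2-(4-hydroxy-6-methyl-1-benzofuran-2-yl)-3-methoxybenzamide
Conditions: 2-aminoethanol (10 equiv, neat), 90 °C
Reagents that add atoms: 2-aminoethanol, NCCO
Why: Aminolysis of a methyl benzoate with one ortho substituent, helped by the hydroxyl of the amine (transesterification and O-to-N shift); phenol and benzofuran are inert to the amine.

Step 6
Reactants: 8 N-(2-hydroxyethyl)-2-(4-hydroxy-6-methyl-1-benzofuran-2-yl)-3-methoxybenzamide
Product: 9 2-{2-[(2-hydroxyethyl)carbamoyl]-6-methoxyphenyl}-6-methyl-1-benzofuran-4-yl trifluoromethanesulfonate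
Conditions: PhNTf2 (1.05 equiv), Et3N (1.5 equiv), DMF, 0 °C to rt
Reagents that add atoms: N-phenylbis(trifluoromethanesulfonimide), O=S(=O)(N(c1ccccc1)S(=O)(=O)C(F)(F)F)C(F)(F)F
Why: This mild triflyl donor reacts with phenoxides only, so the primary alcohol and the amide N–H should stay untouched.

Step 7
Reactants: 9 2-{2-[(2-hydroxyethyl)carbamoyl]-6-methoxyphenyl}-6-methyl-1-benzofuran-4-yl trifluoromethanesulfonate
Product: 10 2-{2-[(2-hydroxyethyl)carbamoyl]-6-methoxyphenyl}-3-iodo-6-methyl-1-benzofuran-4-yl trifluoromethanesulfonate
Conditions: NIS (1.1 equiv), TFA (10 mol %), MeCN, dark, 0 °C to rt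
Reagents that add atoms: N-iodosuccinimide, O=C1CCC(=O)N1I
Why: Electrophilic halogenation of a 2-arylbenzofuran at C3, the β-carbon of the enol ether; the benzo ring is deactivated by the triflate, and the anisole ring by the carboxamide, which is ortho or para to both positions that OCH3 activates.

Step 8
Reactants: 10 2-{2-[(2-hydroxyethyl)carbamoyl]-6-methoxyphenyl}-3-iodo-6-methyl-1-benzofuran-4-yl trifluoromethanesulfonate
Product: 11 3-acryloyl-2-{2-[(2-hydroxyethyl)carbamoyl]-6-methoxyphenyl}-6-methyl-1-benzofuran-4-yl trifluoromethanesulfonate
Conditions: CO (3 bar), Bu3SnCH=CH2 (1.2 equiv), Pd2(dba)3 (2.5 mol %), AsPh3 (20 mol %), BHT (trace), THF, 50 °C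
Reagents that add atoms: carbon monoxide, [C-]#[O+]; tributyl(vinyl)stannane, C=C[Sn](CCCC)(CCCC)CCCC
Why: Carbonylative Stille coupling; without chloride, oxidative addition to C–I is much faster than to C–OTf, CO insertion relieves strain at the hindered aryl–Pd bond, and the base-free medium gives the alcohol and amide no chance to trap the acyl–Pd species.

Step 9
Reactants: 11 3-acryloyl-2-{2-[(2-hydroxyethyl)carbamoyl]-6-methoxyphenyl}-6-methyl-1-benzofuran-4-yl trifluoromethanesulfonate
Product: 12 N-(2-hydroxyethyl)-3-methoxy-2-(7-methyl-3-oxo-3H-naphtho[1,8-bc]furan-2-yl)benzamide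
Conditions: Pd(OAc)2 (10 mol %), dppp (12 mol %), 1,2,2,6,6-pentamethylpiperidine (2 equiv), MeCN (0.01 M), 70 °C
Reagents that add atoms: none
Why: Intramolecular Heck reaction on the cationic (triflate) pathway. The aryl group adds to the terminal β-carbon of the enone, as electronics demand, and the 5-exo alternative would bridge C3 and C4 of a benzofuran with only two atoms, so 6-endo closure and β-hydride elimination should give the dienone. The only acid present is the hindered ammonium salt, too weak to activate 12 towards its amide.

Step 10
Reactants: 12 N-(2-hydroxyethyl)-3-methoxy-2-(7-methyl-3-oxo-3H-naphtho[1,8-bc]furan-2-yl)benzamide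
Product: 14 (S)-3'-hydroxy-2-(2-hydroxyethyl)-7-methoxy-7'-methylspiro[isoindoline-1,2'-naphtho[1,8-bc]furan]-3-one, via hydroxynaphthofuranium phosphate ion pair 13 (not isolated)
Conditions: TRIP [3,3'-bis(2,4,6-triisopropylphenyl)-1,1'-binaphthyl-2,2'-diyl hydrogen phosphate] (10 mol %, whichever enantiomer leads to (S)-14), 4 Å MS, toluene–CH2Cl2 (4:1), −20 °C
Reagents that add atoms: none
Why: Proposed new method: the acidic proton of the catalyst goes to the C3' carbonyl oxygen of 12, the most basic oxygen because protonation gives the fully aromatic cation 13, while the phosphoryl oxygen holds the amide N–H, so both partners of the new bond sit on one chiral phosphate. N2 then attacks C1 of the cation (5-exo-trig, the only ring closed), the phosphate takes the N–H proton and the catalyst is released; in sum this is an intramolecular aza-Michael addition to the enone C3'(=O)–C2a'=C1 that dearomatises the furan and is paid for by the new naphthalene ring. The closest known reaction types are phosphoric-acid-catalysed conjugate additions of N–H and O–H nucleophiles to ortho-quinone methides and phosphoric-acid-catalysed N,O-acetalisations with amides; new are a 3-acylbenzofuran as acceptor and a tetrasubstituted N,O-ketal carbon as product. The stereocentre C1 is controlled by the catalyst alone: the anisole ring stands roughly perpendicular to the flat tricycle with the carboxamide above or below it, the two mirror-image rotamers interconvert by rotation about C1–C7a (one flank of this axis is the bare ring oxygen O1'), and the catalyst pocket selects the rotamer that closes faster (Curtin–Hammett, dynamic kinetic control). The step needs N- over O-attack of the amide (O-attack gives an imidate that reverts under the same acid, whereas the lactam is the sink), attack by the amide and not by the primary alcohol (five- against eight-membered ring), and no erosion afterwards. The last point rests on thermodynamics and mildness: the reverse reaction must destroy a naphthalene ring, and an acceptor as basic as 12 should be activated by an acid too weak, at a temperature too low, to ionise C1–O1' of 14. Molecular sieves keep out water, which would open 13 to the diaryl ketone and so to the uncontrolled N-acyliminium channel. Because the step is an isomerisation and the last of the route, nothing touches the labile centre after it is made.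

## Compound list

1 | orcinol (5-methylbenzene-1,3-diol) | Cc1cc(O)cc(O)c1 | starting material
2 | 2-iodo-5-methylbenzene-1,3-diol | Cc1cc(O)c(I)c(O)c1 | intermediate
3 | methyl 2-bromo-3-methoxybenzoate | COC(=O)c1cccc(OC)c1Br | starting material
4 | methyl 3-methoxy-2-[(trimethylsilyl)ethynyl]benzoate | COC(=O)c1cccc(OC)c1C#C[Si](C)(C)C | intermediate
5 | methyl 2-ethynyl-3-methoxybenzoate | COC(=O)c1cccc(OC)c1C#C | intermediate
6 | methyl 2-[(2,6-dihydroxy-4-methylphenyl)ethynyl]-3-methoxybenzoate (not isolated) | COC(=O)c1cccc(OC)c1C#Cc1c(O)cc(C)cc1O | intermediate
7 | methyl 2-(4-hydroxy-6-methyl-1-benzofuran-2-yl)-3-methoxybenzoate | COC(=O)c1cccc(OC)c1-c1cc2c(O)cc(C)cc2o1 | intermediate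
8 | N-(2-hydroxyethyl)-2-(4-hydroxy-6-methyl-1-benzofuran-2-yl)-3-methoxybenzamide | COc1cccc(C(=O)NCCO)c1-c1cc2c(O)cc(C)cc2o1 | intermediate
9 | 2-{2-[(2-hydroxyethyl)carbamoyl]-6-methoxyphenyl}-6-methyl-1-benzofuran-4-yl trifluoromethanesulfonate | COc1cccc(C(=O)NCCO)c1-c1cc2c(OS(=O)(=O)C(F)(F)F)cc(C)cc2o1 | intermediate
10 | 2-{2-[(2-hydroxyethyl)carbamoyl]-6-methoxyphenyl}-3-iodo-6-methyl-1-benzofuran-4-yl trifluoromethanesulfonate | COc1cccc(C(=O)NCCO)c1-c1oc2cc(C)cc(OS(=O)(=O)C(F)(F)F)c2c1I | intermediate
11 | 3-acryloyl-2-{2-[(2-hydroxyethyl)carbamoyl]-6-methoxyphenyl}-6-methyl-1-benzofuran-4-yl trifluoromethanesulfonate | COc1cccc(C(=O)NCCO)c1-c1oc2cc(C)cc(OS(=O)(=O)C(F)(F)F)c2c1C(=O)C=C | intermediate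
12 | N-(2-hydroxyethyl)-3-methoxy-2-(7-methyl-3-oxo-3H-naphtho[1,8-bc]furan-2-yl)benzamide | COc1cccc(C(=O)NCCO)c1-c1oc2cc(C)cc3C=CC(=O)c1c23 | intermediate
13 | O-protonated 12, 3-hydroxy-2-aryl-7-methylnaphtho[1,8-bc]furan-1-ium (cation shown; counter-ion is the catalyst phosphate; not isolated) | COc1cccc(C(=O)NCCO)c1C1=[O+]c2cc(C)cc3ccc(O)c1c23 | intermediate
14 | (S)-3'-hydroxy-2-(2-hydroxyethyl)-7-methoxy-7'-methylspiro[isoindoline-1,2'-naphtho[1,8-bc]furan]-3-one | COc1cccc2c1[C@]1(Oc3cc(C)cc4ccc(O)c1c34)N(CCO)C2=O | target

## Step count and least certain steps

Total step count: 10. Longest linear sequence: 9 (steps 2–10, from 3).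

**Step 10 (key step).**
- *What may go wrong:*
  - Facial selection may be poor, because the catalyst must tell apart two rotamers that differ only in the side on which the carboxamide lies, and because the free primary hydroxyl can compete for the phosphate.
  - An uncatalysed or trace-acid closure would add racemic material.
  - Binding of the naphthol and lactam of the product to the catalyst could slow turnover.
  - Prolonged contact with acid could erode the result through ionisation of C1–O1'.
- *Fallback (known chemistry, from 12 back to 14):* 12 is closed with an achiral acid (diphenyl phosphate, CH2Cl2, rt) to the racemic spiro-lactam F1. Preparative chromatography on a chiral stationary phase separates 14 from the (R)-enantiomer F2. F2 is re-equilibrated to F1 by warming with trifluoroacetic acid and fed back into the separation.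

**Step 9.**
- *What may go wrong:*
  - Migratory insertion may be slow, because the acryloyl group must turn out of conjugation to reach palladium on C5a'.
  - The vinyl ketone may polymerise.
  - 12 may close thermally to racemic material during heating with base.
- *Fallback (from 11 back to 12):* if insertion is the failing event, the aryl–palladium species is free to transmetalate. The triflate is then exchanged for vinyl (tributyl(vinyl)stannane, Pd(PPh3)4, LiCl, dioxane) to give N-(2-hydroxyethyl)-2-(3-acryloyl-6-methyl-4-vinyl-1-benzofuran-2-yl)-3-methoxybenzamide F3. Ring-closing metathesis (second-generation ruthenium benzylidene catalyst, CH2Cl2, 40 °C) forms C4'=C5' under neutral, cooler conditions.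

**Step 8.**
- *What may go wrong:*
  - Direct vinylation may occur without CO uptake.
  - The crowded C2a' position may undergo protodeiodination.
  - The triflate may engage prematurely.
  - The product may be lost by polymerisation.
- *Fallback (from 10 back to 11):* iodine–magnesium exchange with iPrMgCl·LiCl (3.3 equiv, the first two taken up by O–H and N–H; THF, −40 °C). Magnesium is chosen because 3-lithiobenzofurans ring-open. Addition to acrolein gives the allylic alcohol 2-{2-[(2-hydroxyethyl)carbamoyl]-6-methoxyphenyl}-3-(1-hydroxyallyl)-6-methyl-1-benzofuran-4-yl trifluoromethanesulfonate F4. MnO2 (CH2Cl2) oxidises it selectively at the activated carbinol.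

**Step 7.**
- *What may go wrong:* iodination may go to the wrong ring (positions ortho and para to O1', or the anisole ring), or may be sluggish because C2a' lies between the twisted aryl group and the triflate.
- *Fallback (from 2 and 5 back to 10):* here the mechanism fixes the position of iodine.
  1. 2 is mono-triflated (PhNTf2, 1 equiv) to 3-hydroxy-2-iodo-5-methylphenyl trifluoromethanesulfonate F5.
  2. F5 is coupled with 5 at rt (Sonogashira) to methyl 2-{[2-hydroxy-4-methyl-6-(triflyloxy)phenyl]ethynyl}-3-methoxybenzoate F6.
  3. Iodocyclisation (I2, NaHCO3, MeCN) gives methyl 2-[3-iodo-6-methyl-4-(triflyloxy)-1-benzofuran-2-yl]-3-methoxybenzoate F7.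
  4. Aminolysis with 2-aminoethanol at rt gives 10. It is catalysed by 1,5,7-triazabicyclo[4.4.0]dec-5-ene, which works here because no phenol is left to quench the catalyst.

## Further compounds

F1 | step 10 | rac-3'-hydroxy-2-(2-hydroxyethyl)-7-methoxy-7'-methylspiro[isoindoline-1,2'-naphtho[1,8-bc]furan]-3-one | COc1cccc2c1C1(Oc3cc(C)cc4ccc(O)c1c34)N(CCO)C2=O
F2 | step 10 | (R)-3'-hydroxy-2-(2-hydroxyethyl)-7-methoxy-7'-methylspiro[isoindoline-1,2'-naphtho[1,8-bc]furan]-3-one | COc1cccc2c1[C@@]1(Oc3cc(C)cc4ccc(O)c1c34)N(CCO)C2=O
F3 | step 9 | N-(2-hydroxyethyl)-2-(3-acryloyl-6-methyl-4-vinyl-1-benzofuran-2-yl)-3-methoxybenzamide | COc1cccc(C(=O)NCCO)c1-c1oc2cc(C)cc(C=C)c2c1C(=O)C=C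
F4 | step 8 | 2-{2-[(2-hydroxyethyl)carbamoyl]-6-methoxyphenyl}-3-(1-hydroxyallyl)-6-methyl-1-benzofuran-4-yl trifluoromethanesulfonate (racemic) | COc1cccc(C(=O)NCCO)c1-c1oc2cc(C)cc(OS(=O)(=O)C(F)(F)F)c2c1C(O)C=C
F5 | step 7 | 3-hydroxy-2-iodo-5-methylphenyl trifluoromethanesulfonate | Cc1cc(O)c(I)c(OS(=O)(=O)C(F)(F)F)c1
F6 | step 7 | methyl 2-{[2-hydroxy-4-methyl-6-(triflyloxy)phenyl]ethynyl}-3-methoxybenzoate | COC(=O)c1cccc(OC)c1C#Cc1c(O)cc(C)cc1OS(=O)(=O)C(F)(F)F
F7 | step 7 | methyl 2-[3-iodo-6-methyl-4-(triflyloxy)-1-benzofuran-2-yl]-3-methoxybenzoate | COC(=O)c1cccc(OC)c1-c1oc2cc(C)cc(OS(=O)(=O)C(F)(F)F)c2c1I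
A1 | alternative 1 | 1-bromo-2,8-bis(methoxymethoxy)-6-methylnaphthalene | COCOc1ccc2cc(C)cc(OCOC)c2c1Br
A2 | alternative 1 | 3-methoxyphthalic anhydride | COc1cccc2C(=O)OC(=O)c12
A3 | alternative 1 | 2-[2,8-bis(methoxymethoxy)-6-methyl-1-naphthoyl]-3-methoxybenzoic acid | COCOc1ccc2cc(C)cc(OCOC)c2c1C(=O)c1c(OC)cccc1C(=O)O
A4 | alternative 2 | 3-methylnaphthalene-1,7-diol | Cc1cc(O)c2cc(O)ccc2c1
A5 | alternative 2 | 3-hydroxy-2-(2-hydroxyethyl)-4-methoxyisoindolin-1-one (racemic) | COc1cccc2c1C(O)N(CCO)C2=O
A6 | alternative 2 | 3-(2,8-dihydroxy-6-methylnaphthalen-1-yl)-2-(2-hydroxyethyl)-4-methoxyisoindolin-1-one (racemic) | COc1cccc2c1C(c1c(O)ccc3cc(C)cc(O)c13)N(CCO)C2=O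
A7 | alternative 2 | 3-(8-hydroxy-6-methyl-2-oxonaphthalen-1(2H)-ylidene)-2-(2-hydroxyethyl)-4-methoxyisoindolin-1-one | COc1cccc2c1C(=C1C(=O)C=Cc3cc(C)cc(O)c13)N(CCO)C2=O
A8 | alternative 3 | N-[2-(tert-butyldimethylsilyloxy)ethyl]-3-methoxybenzamide | COc1cccc(C(=O)NCCO[Si](C)(C)C(C)(C)C)c1
A9 | alternative 3 | 3-(benzyloxy)-7-methyl-2H-naphtho[1,8-bc]furan-2-one | O=C1Oc2cc(C)cc3ccc(OCc4ccccc4)c1c23
A10 | alternative 3 | 3-[2-(benzyloxy)-8-hydroxy-6-methylnaphthalen-1-yl]-2-[2-(tert-butyldimethylsilyloxy)ethyl]-3-hydroxy-4-methoxyisoindolin-1-one (racemic) | COc1cccc2c1C(O)(c1c(OCc3ccccc3)ccc3cc(C)cc(O)c13)N(CCO[Si](C)(C)C(C)(C)C)C2=O
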